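**Plan**

- The retrosynthesis cuts C2–C3 and O1–C8a of the pyran ring (ring C) together, as a retro-oxa-[4+2]. C2=O1 becomes the carbonyl group of 3,4,5-trimethoxybenzaldehyde; C3=C4–C4a=C8a becomes a diene.
- The enabling feature is that C4a–C8a is the bond shared by ring C and ring A. It can serve as a diene double bond only if ring A is carried in 5,6-dihydro form (C5 and C6 sp3).
- Ring A is therefore taken back to 2,3-dimethoxycyclohex-2-en-1-one (ketone carbon = C8a, enol ether carbons = C8 and C7); acetaldehyde supplies C4 and C3.
- The ketone oxygen stays on C8a as a silyloxy group. It makes C3 the nucleophilic diene terminus and then leaves as silanol, so the cycloadduct is already at the oxidation level of the arene and no oxidant is needed.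
- Forward order: cyclohexane-1,3-dione → 2,3-dimethoxy enone → aldol and dehydration → silyl trienol ether → asymmetric hetero-Diels–Alder reaction (ring C closes) → ring A aromatizes last, in the same flask.
- The only stereocenter, C2, is set in the cycloaddition by a chiral chromium catalyst (Si face of the aldehyde) and its C–O bond is not broken afterwards.

Key step: step 6

Remark: 2,3-dimethoxycyclohex-2-en-1-one is assumed not to be a stock chemical and is made from cyclohexane-1,3-dione.

**Step 1**
Reactants: 1 cyclohexane-1,3-dione
Product: 2 2-diazocyclohexane-1,3-dione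
Conditions: p-ABSA (1.05 equiv), Et3N, MeCN, 0 °C to rt
Reagents that add atoms: 4-acetamidobenzenesulfonyl azide (p-ABSA), CC(=O)Nc1ccc(cc1)S(=O)(=O)N=[N+]=[N-]
Why: Regitz diazo transfer to the doubly activated C2 methylene of a cyclic 1,3-dione is a standard reaction and creates no stereocenter.

**Step 2**
Reactants: 2 2-diazocyclohexane-1,3-dione
Product: 4 2,3-dimethoxycyclohex-2-en-1-one, via 2-methoxycyclohexane-1,3-dione 3 (not isolated)
Conditions: Rh2(OAc)4 (1 mol %), MeOH, 60 °C; then HC(OMe)3, TsOH·H2O (cat.), rt
Reagents that add atoms: methanol, CO; trimethyl orthoformate, COC(OC)OC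
Why: Rhodium carbenoid O–H insertion into methanol should place the methoxy group on C2, and acid-catalysed enol ether formation of the symmetrical vinylogous acid with orthoformate (the usual preparation of 3-alkoxycyclohexenones) should give a single vinylogous ester without a stereocenter.

**Step 3**
Reactants: 4 2,3-dimethoxycyclohex-2-en-1-one; 5 acetaldehyde
Product: 6 6-(1-hydroxyethyl)-2,3-dimethoxycyclohex-2-en-1-one (racemic, both diastereomers)
Conditions: LDA (1.1 equiv), THF, −78 °C; MeCHO, −78 °C; AcOH quench
Reagents that add atoms: none
Why: Kinetic deprotonation of a 3-alkoxycyclohexenone occurs at C6 (Stork–Danheiser enolate; C2 carries no hydrogen) and the lithium enolate should undergo aldol addition to acetaldehyde; the two new stereocenters are uncontrolled and are erased in steps 4 and 5.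

**Step 4**
Reactants: 6 6-(1-hydroxyethyl)-2,3-dimethoxycyclohex-2-en-1-one
Product: 8 (E)-6-ethylidene-2,3-dimethoxycyclohex-2-en-1-one, via mesylate 7 (not isolated)
Conditions: MsCl, Et3N, CH2Cl2, 0 °C; then DBU, 0 °C, short reaction time
Reagents that add atoms: none
Why: Mesylation and E1cB elimination of the β-mesyloxy ketone is the standard dehydration of such aldols and should give the exocyclic enone, E by thermodynamic preference (the geometry is lost in step 5).

**Step 5**
Reactants: 8 (E)-6-ethylidene-2,3-dimethoxycyclohex-2-en-1-one
Product: 9 1-ethenyl-3,4-dimethoxy-2-(triethylsilyloxy)cyclohexa-1,3-diene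
Conditions: KHMDS (1.1 equiv), THF, −78 °C; TESCl, −78 to 0 °C; pentane, filtration under argon, used at once
Reagents that add atoms: chlorotriethylsilane (TESCl), CC[Si](CC)(CC)Cl
Why: With C2 and C6 fully substituted only an extended enolate can form, and γ-deprotonation of the ethylidene methyl group (charge on C6 and the terminal carbon) should be preferred over deprotonation at C4 (charge on the methoxy-bearing C2), after which O-silylation gives the silyl trienol ether (the usual route from enones to 1-silyloxydienes).

**Step 6**
Reactants: 9 1-ethenyl-3,4-dimethoxy-2-(triethylsilyloxy)cyclohexa-1,3-diene (1.5 equiv); 10 3,4,5-trimethoxybenzaldehyde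
Product: 12 (2S)-7,8,3',4',5'-pentamethoxyflavan, via cycloadduct 11 (not isolated)
Conditions: CrCl(L) (5 mol %; trivalent chromium; L = dianion of the Schiff base of 3-(1-adamantyl)-2-hydroxy-5-methylbenzaldehyde and (1S,2R)-1-aminoindan-2-ol), 4 Å MS, acetone, rt; then CF3CO2H (0.2 equiv), CH2Cl2, −20 to 0 °C
Reagents that add atoms: none
Why: Proposed new method: the chromium Lewis acid should bind the aldehyde, and the exocyclic 1-silyloxydiene C3=C4–C4a=C8a of 9 should add across C=O in a concerted, asynchronous oxa-[4+2] cycloaddition (C3 to the carbonyl carbon, C8a to the carbonyl oxygen), which closes the pyran ring (ring C) by intermolecular cycloaddition with both ring bonds formed at once. Acid should then ionize the C8a–OSiEt3 bond of silyl ketal 11; the extended oxocarbenium ion loses H-6, and the resulting isotoluene-type triene tautomerizes (protonation at C4, loss of H-5) to the benzene ring A, so ring A is not closed but aromatized without an oxidant. The closest known reaction type is the catalytic asymmetric hetero-Diels–Alder reaction of 1-alkoxy- and 1-silyloxydienes with aldehydes under tridentate Schiff-base chromium chloride catalysis, which has not been run on a dihydroarene triene whose oxygen-bearing terminus is a fully substituted ring carbon. C2 is set by the catalyst, which should expose the Si face of the aldehyde to C3; the (1S,2R) antipode is chosen by analogy with its expected sense for 1-methoxybutadiene, and the mirror-image complex is used instead if a first run shows the opposite sense, while C8a of 11 is transient and is erased. The step needs C3 as the nucleophilic terminus and C8a as the oxygen acceptor, which the silyloxy group on C8a and the methoxy group on C7 secure by stabilizing positive charge at C8a and C7 as C3 bonds, and the unsubstituted C3 is the only unhindered terminus, which disfavors reaction of the ring diene C4a=C8a–C8=C7 at quaternary C4a. In the aromatization the C8a–OSi bond must break and not C8a–O1: silanol loss is irreversible, opening at C8a–O1 is reversible because the C4=C4a geometry holds the oxygen next to C8a, and the C2–O1 bond is never touched, so C2 keeps its configuration.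

**Compound list**

1 | cyclohexane-1,3-dione | O=C1CCCC(=O)C1 | starting material
2 | 2-diazocyclohexane-1,3-dione | [N-]=[N+]=C1C(=O)CCCC1=O | intermediate
3 | 2-methoxycyclohexane-1,3-dione (not isolated) | COC1C(=O)CCCC1=O | intermediate
4 | 2,3-dimethoxycyclohex-2-en-1-one | COC1=C(OC)C(=O)CCC1 | intermediate
5 | acetaldehyde | CC=O | starting material
6 | 6-(1-hydroxyethyl)-2,3-dimethoxycyclohex-2-en-1-one (racemic, both diastereomers) | COC1=C(OC)C(=O)C(C(C)O)CC1 | intermediate
7 | 1-(3,4-dimethoxy-2-oxocyclohex-3-en-1-yl)ethyl methanesulfonate (mesylate, not isolated) | COC1=C(OC)C(=O)C(C(C)OS(C)(=O)=O)CC1 | intermediate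
8 | (E)-6-ethylidene-2,3-dimethoxycyclohex-2-en-1-one | C/C=C1\CCC(OC)=C(OC)C1=O | intermediate
9 | 1-ethenyl-3,4-dimethoxy-2-(triethylsilyloxy)cyclohexa-1,3-diene | C=CC1=C(O[Si](CC)(CC)CC)C(OC)=C(OC)CC1 | intermediate
10 | 3,4,5-trimethoxybenzaldehyde | COc1cc(C=O)cc(OC)c1OC | starting material
11 | (2S,8aS)-7,8-dimethoxy-8a-(triethylsilyloxy)-2-(3,4,5-trimethoxyphenyl)-3,5,6,8a-tetrahydro-2H-chromene (endo cycloadduct expected, aryl cis to C8; the C8a configuration is of no consequence; not isolated) | COc1cc([C@@H]2CC=C3CCC(OC)=C(OC)[C@]3(O[Si](CC)(CC)CC)O2)cc(OC)c1OC | intermediate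
12 | (2S)-7,8,3',4',5'-pentamethoxyflavan | COc1cc([C@@H]2CCc3ccc(OC)c(OC)c3O2)cc(OC)c1OC | target

Total step count: 6. Longest linear sequence: 6 steps (from cyclohexane-1,3-dione).

**Steps most likely to fail**

1. Step 6 (proposed new method). The addition may run stepwise as a vinylogous Mukaiyama aldol without ring closure, giving an open-chain adduct whose later closure would ionize at C2 and lose configuration. Facial selectivity may be poor with the electron-rich aromatic aldehyde. The ketal may open at C8a–O1 during aromatization, and the triene may be oxidized by air before it reacts.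
 Fallback (known chemistry), setting out from aldehyde 10 and returning at 12: Claisen–Schmidt condensation of 10 with commercial 2'-hydroxy-3',4'-dimethoxyacetophenone (KOH, EtOH) should give (E)-1-(2-hydroxy-3,4-dimethoxyphenyl)-3-(3,4,5-trimethoxyphenyl)prop-2-en-1-one F1. Oxa-Michael cyclization (NaOAc, EtOH, reflux) should give racemic 7,8-dimethoxy-2-(3,4,5-trimethoxyphenyl)chroman-4-one F2. Asymmetric transfer hydrogenation run as a kinetic resolution (RhCl(C5Me5)[(S,S)-TsNCHPhCHPhNH2], HCO2H/Et3N, EtOAc, stopped near half conversion) should reduce the (2S)-enantiomer to (2S,4S)-7,8-dimethoxy-2-(3,4,5-trimethoxyphenyl)chroman-4-ol F3, which is separated from the unreacted (2R)-ketone. Ionic deoxygenation of the benzylic C4–OH (Et3SiH, CF3CO2H, CH2Cl2, −20 °C) should then give 12.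

2. Step 5. Deprotonation may occur at C4 and not at the ethylidene methyl group, after which the wrong trienol ether tautomerizes irreversibly to an aryl silyl ether. The correct triene may also be lost by air oxidation to the styrene.
 Fallback, setting out from enone 4 and returning at 9: the lithium enolate of 4 (LDA, THF, −78 °C) is added to (phenylselanyl)acetaldehyde to give 6-[1-hydroxy-2-(phenylselanyl)ethyl]-2,3-dimethoxycyclohex-2-en-1-one F4. Treatment with MsCl/Et3N (elimination of the β-hydroxy selenide) should give 6-ethenyl-2,3-dimethoxycyclohex-2-en-1-one F5. Its C6–H is both α to the ketone and allylic, so KHMDS followed by TESCl should give 9 with the site of deprotonation fixed.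

3. Step 4. The cross-conjugated dienone may tautomerize to 6-ethyl-2,3-dimethoxyphenol under the basic elimination conditions.
 Fallback, setting out from enone 4 and returning at 8: the lithium enolate of 4 is C-phosphinylated with ClP(OEt)2 to diethyl (3,4-dimethoxy-2-oxocyclohex-3-en-1-yl)phosphonite F6, which is oxidized in the same flask (H2O2) to diethyl (3,4-dimethoxy-2-oxocyclohex-3-en-1-yl)phosphonate F7. Horner–Wadsworth–Emmons olefination of acetaldehyde 5 under mild conditions (LiCl, iPr2NEt, MeCN) should give 8 without a separate elimination step.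

**Further compounds**

F1 | step 6 | (E)-1-(2-hydroxy-3,4-dimethoxyphenyl)-3-(3,4,5-trimethoxyphenyl)prop-2-en-1-one | COc1cc(/C=C/C(=O)c2ccc(OC)c(OC)c2O)cc(OC)c1OC
F2 | step 6 | racemic 7,8-dimethoxy-2-(3,4,5-trimethoxyphenyl)chroman-4-one | COc1cc(C2CC(=O)c3ccc(OC)c(OC)c3O2)cc(OC)c1OC
F3 | step 6 | (2S,4S)-7,8-dimethoxy-2-(3,4,5-trimethoxyphenyl)chroman-4-ol | COc1cc([C@@H]2C[C@H](O)c3ccc(OC)c(OC)c3O2)cc(OC)c1OC
F4 | step 5 | 6-[1-hydroxy-2-(phenylselanyl)ethyl]-2,3-dimethoxycyclohex-2-en-1-one | COC1=C(OC)C(=O)C(C(O)C[Se]c2ccccc2)CC1
F5 | step 5 | 6-ethenyl-2,3-dimethoxycyclohex-2-en-1-one | COC1=C(OC)C(=O)C(C=C)CC1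
F6 | step 4 | diethyl (3,4-dimethoxy-2-oxocyclohex-3-en-1-yl)phosphonite | CCOP(OCC)C1CCC(OC)=C(OC)C1=O
F7 | step 4 | diethyl (3,4-dimethoxy-2-oxocyclohex-3-en-1-yl)phosphonate | CCOP(=O)(OCC)C1CCC(OC)=C(OC)C1=O
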